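The isoflavone is disconnected at the C3–C4 bond of the pyranone ring. C4 is a carbonyl carbon and C3 carries the B-ring aryl group, so an aldehyde-derived acyl anion at C4 can add to an aryl ketone at C3 tethered through O1–C2. A carbene-catalysed intramolecular crossed benzoin reaction forms this bond, closes the pyranone ring and gives a 3-hydroxyisoflavanone that needs only loss of water across C2–C3. The precursor is a salicylaldehyde whose phenol oxygen carries the CH2–C(=O) unit of the 2,2-dimethylchromenyl ketone. Both phenols travel as MOM ethers, because the chromene C3=C4 and isoflavone C2=C3 double bonds forbid hydrogenolysis.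

Key step: step 9

Remark: the target has no stereocentre, so the achiral compound as drawn is made; the carbinol centre created in step 9 is racemic and is erased in step 10.

Step 1
Reactants: 1 5-hydroxyvanillin (3,4-dihydroxy-5-methoxybenzaldehyde)
Product: 2 3-hydroxy-5-methoxy-4-(methoxymethoxy)benzaldehyde
Conditions: MOMCl (1.05 equiv), K2CO3 (1.1 equiv), acetone, 0 °C → rt
Reagents that add atoms: chloromethyl methyl ether (MOMCl), COCCl
Why: Williamson-type O-alkylation (MOM protection) in which one equivalent of carbonate ionises only the 4-OH, para to the formyl group and much the more acidic, so O4 is protected and the 3-OH stays free.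

Step 2
Reactants: 2 3-hydroxy-5-methoxy-4-(methoxymethoxy)benzaldehyde; 3 3-chloro-3-methylbut-1-yne
Product: 4 3-methoxy-4-(methoxymethoxy)-5-[(2-methylbut-3-yn-2-yl)oxy]benzaldehyde
Conditions: DBU, CuCl2·2H2O (cat.), MeCN, 0 °C → rt
Reagents that add atoms: none
Why: Copper-catalysed O-propargylation of a phenol with a tertiary propargylic chloride is the standard way to aryl 1,1-dimethylpropargyl ethers, and the aldehyde and MOM ether are inert to DBU at this temperature.

Step 3
Reactants: 4 3-methoxy-4-(methoxymethoxy)-5-[(2-methylbut-3-yn-2-yl)oxy]benzaldehyde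
Product: 5 7-methoxy-8-(methoxymethoxy)-2,2-dimethyl-2H-chromene-5-carbaldehyde
Conditions: PhNEt2, 180 °C
Reagents that add atoms: none
Why: Thermal aryl propargyl ether Claisen rearrangement, then enolisation, 1,5-hydrogen shift and 6π-oxa-electrocyclisation, can engage only the free ortho position between the ether oxygen and the formyl group (the other ortho carbon bears OMOM), so a single chromene regioisomer is expected.

Step 4
Reactants: 5 7-methoxy-8-(methoxymethoxy)-2,2-dimethyl-2H-chromene-5-carbaldehyde
Product: 6 racemic 1-[7-methoxy-8-(methoxymethoxy)-2,2-dimethyl-2H-chromen-5-yl]ethan-1-ol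
Conditions: MeMgBr, THF, −78 → 0 °C
Reagents that add atoms: methylmagnesium bromide, C[Mg]Br
Why: Grignard 1,2-addition to an aryl aldehyde; the new carbinol centre forms without control as a racemate and is removed by the oxidation in step 5.

Step 5
Reactants: 6 racemic 1-[7-methoxy-8-(methoxymethoxy)-2,2-dimethyl-2H-chromen-5-yl]ethan-1-ol
Product: 7 1-[7-methoxy-8-(methoxymethoxy)-2,2-dimethyl-2H-chromen-5-yl]ethan-1-one
Conditions: IBX, DMSO, rt
Reagents that add atoms: none
Why: IBX oxidation of a secondary benzylic alcohol to the aryl methyl ketone runs under neutral conditions that leave the MOM acetal and the chromene olefin untouched.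

Step 6
Reactants: 7 1-[7-methoxy-8-(methoxymethoxy)-2,2-dimethyl-2H-chromen-5-yl]ethan-1-one
Product: 9 2-bromo-1-[7-methoxy-8-(methoxymethoxy)-2,2-dimethyl-2H-chromen-5-yl]ethan-1-one, via {[1-(7-methoxy-8-(methoxymethoxy)-2,2-dimethyl-2H-chromen-5-yl)ethenyl]oxy}trimethylsilane 8 (not isolated)
Conditions: LiHMDS, TMSCl, THF, −78 °C; solvent exchange, then NBS (1.05 equiv), THF, −78 → 0 °C
Reagents that add atoms: N-bromosuccinimide, O=C1CCC(=O)N1Br
Why: α-Bromination of a ketone through its silyl enol ether: only the methyl group can enolise, and the silyl enol ether is far more nucleophilic towards NBS than the chromene olefin or the arene, so bromine is delivered to the α-carbon alone without forming HBr.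

Step 7
Reactants: 10 2,4-dihydroxybenzaldehyde
Product: 11 2-hydroxy-4-(methoxymethoxy)benzaldehyde
Conditions: MOMCl (1.05 equiv), K2CO3 (1.1 equiv), acetone, 0 °C → rt
Reagents that add atoms: chloromethyl methyl ether (MOMCl), COCCl
Why: Williamson-type MOM protection selective for the 4-OH, because the 2-OH is hydrogen-bonded to the formyl group and less acidic.

Step 8
Reactants: 9 2-bromo-1-[7-methoxy-8-(methoxymethoxy)-2,2-dimethyl-2H-chromen-5-yl]ethan-1-one; 11 2-hydroxy-4-(methoxymethoxy)benzaldehyde
Product: 12 2-{2-[7-methoxy-8-(methoxymethoxy)-2,2-dimethyl-2H-chromen-5-yl]-2-oxoethoxy}-4-(methoxymethoxy)benzaldehyde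
Conditions: K2CO3 (1.2 equiv), acetone, rt
Reagents that add atoms: none
Why: Williamson ether synthesis (SN2 of the phenoxide on a phenacyl-type bromide), which at room temperature with carbonate should be much faster than aldol condensation of the product.

Step 9
Reactants: 12 2-{2-[7-methoxy-8-(methoxymethoxy)-2,2-dimethyl-2H-chromen-5-yl]-2-oxoethoxy}-4-(methoxymethoxy)benzaldehyde
Product: 13 racemic 3-hydroxy-3-[7-methoxy-8-(methoxymethoxy)-2,2-dimethyl-2H-chromen-5-yl]-7-(methoxymethoxy)chroman-4-one
Conditions: 2-(pentafluorophenyl)-6,7-dihydro-5H-pyrrolo[2,1-c][1,2,4]triazol-2-ium tetrafluoroborate (15 mol%), Et3N (15 mol%), toluene, N2, rt → 40 °C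
Reagents that add atoms: none
Why: The carbene freed from the triazolium salt adds to the aldehyde carbon, and proton transfer gives the Breslow enaminol, an acyl-anion equivalent at the future C4; it attacks the tethered aryl ketone carbon (future C3), and collapse of the adduct releases the carbene and the tertiary α-ketol. The closest known reaction type is the NHC-catalysed intramolecular crossed aldehyde–ketone benzoin cyclisation of 2-(2-oxo-2-arylethoxy)benzaldehydes to 3-aryl-3-hydroxychroman-4-ones. The pyranone ring (C4, C4a, C8a, O1, C2, C3) closes 6-exo-trig, the ketone oxygen staying outside the ring. The new carbinol centre C3 is under no control with the achiral catalyst and forms as a racemate, which is harmless because step 10 removes it. The step needs chemoselectivity for acyl-anion addition over base-induced aldol condensation of the O-bound methylene onto the aldehyde (leading to a 2-aroylbenzofuran) and over intermolecular homo-benzoin. A weak amine base in catalytic amount, the intramolecular six-membered closure, and a ketone that is activated by its α-aryloxy group and cannot enolise on the aryl side secure this.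

Step 10
Reactants: 13 racemic 3-hydroxy-3-[7-methoxy-8-(methoxymethoxy)-2,2-dimethyl-2H-chromen-5-yl]-7-(methoxymethoxy)chroman-4-one
Product: 14 3-[7-methoxy-8-(methoxymethoxy)-2,2-dimethyl-2H-chromen-5-yl]-7-(methoxymethoxy)-4H-chromen-4-one
Conditions: Burgess reagent (2 equiv), THF, rt → 50 °C
Reagents that add atoms: none
Why: Burgess dehydration of a tertiary alcohol by syn-elimination of its sulfamate ester; only C2 carries β-hydrogens, so the double bond can form only across C2–C3, giving the conjugated chromone and removing the racemic centre.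

Step 11
Reactants: 14 3-[7-methoxy-8-(methoxymethoxy)-2,2-dimethyl-2H-chromen-5-yl]-7-(methoxymethoxy)-4H-chromen-4-one
Product: 15 7-hydroxy-3-(8-hydroxy-7-methoxy-2,2-dimethyl-2H-chromen-5-yl)-4H-chromen-4-one (target, achiral)
Conditions: HCl (2 M aq.), MeOH–THF, 45 °C
Reagents that add atoms: none
Why: Acid-catalysed acetal cleavage of both aryl MOM ethers under dilute protic acid, conditions that the isoflavone and the aryl methyl ether tolerate and that are kept mild to spare the 2,2-dimethylchromene olefin.

Compound list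
1 | 5-hydroxyvanillin (3,4-dihydroxy-5-methoxybenzaldehyde) | COc1cc(C=O)cc(O)c1O | starting material
2 | 3-hydroxy-5-methoxy-4-(methoxymethoxy)benzaldehyde | COCOc1c(O)cc(C=O)cc1OC | intermediate
3 | 3-chloro-3-methylbut-1-yne | CC(C)(Cl)C#C | starting material
4 | 3-methoxy-4-(methoxymethoxy)-5-[(2-methylbut-3-yn-2-yl)oxy]benzaldehyde | COCOc1c(OC)cc(C=O)cc1OC(C)(C)C#C | intermediate
5 | 7-methoxy-8-(methoxymethoxy)-2,2-dimethyl-2H-chromene-5-carbaldehyde | COCOc1c(OC)cc(C=O)c2C=CC(C)(C)Oc12 | intermediate
6 | racemic 1-[7-methoxy-8-(methoxymethoxy)-2,2-dimethyl-2H-chromen-5-yl]ethan-1-ol | COCOc1c(OC)cc(C(C)O)c2C=CC(C)(C)Oc12 | intermediate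
7 | 1-[7-methoxy-8-(methoxymethoxy)-2,2-dimethyl-2H-chromen-5-yl]ethan-1-one | COCOc1c(OC)cc(C(C)=O)c2C=CC(C)(C)Oc12 | intermediate
8 | {[1-(7-methoxy-8-(methoxymethoxy)-2,2-dimethyl-2H-chromen-5-yl)ethenyl]oxy}trimethylsilane | COCOc1c(OC)cc(C(=C)O[Si](C)(C)C)c2C=CC(C)(C)Oc12 | intermediate (not isolated)
9 | 2-bromo-1-[7-methoxy-8-(methoxymethoxy)-2,2-dimethyl-2H-chromen-5-yl]ethan-1-one | COCOc1c(OC)cc(C(=O)CBr)c2C=CC(C)(C)Oc12 | intermediate
10 | 2,4-dihydroxybenzaldehyde | O=Cc1ccc(O)cc1O | starting material
11 | 2-hydroxy-4-(methoxymethoxy)benzaldehyde | COCOc1ccc(C=O)c(O)c1 | intermediate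
12 | 2-{2-[7-methoxy-8-(methoxymethoxy)-2,2-dimethyl-2H-chromen-5-yl]-2-oxoethoxy}-4-(methoxymethoxy)benzaldehyde | O=Cc1ccc(OCOC)cc1OCC(=O)c1cc(OC)c(OCOC)c2OC(C)(C)C=Cc12 | intermediate
13 | racemic 3-hydroxy-3-[7-methoxy-8-(methoxymethoxy)-2,2-dimethyl-2H-chromen-5-yl]-7-(methoxymethoxy)chroman-4-one | COc1cc(C2(O)COc3cc(OCOC)ccc3C2=O)c2C=CC(C)(C)Oc2c1OCOC | intermediate
14 | 3-[7-methoxy-8-(methoxymethoxy)-2,2-dimethyl-2H-chromen-5-yl]-7-(methoxymethoxy)-4H-chromen-4-one | COc1cc(-c2coc3cc(OCOC)ccc3c2=O)c2C=CC(C)(C)Oc2c1OCOC | intermediate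
15 | 7-hydroxy-3-(8-hydroxy-7-methoxy-2,2-dimethyl-2H-chromen-5-yl)-4H-chromen-4-one | COc1cc(-c2coc3cc(O)ccc3c2=O)c2c(c1O)OC(C)(C)C=C2 | target

Total step count: 11. Longest linear sequence: 10 (steps 1–6 and 8–11, from 5-hydroxyvanillin).

Steps most likely to fail

Step 9: the carbene adduct may add too slowly to the ortho-substituted, electron-rich aryl ketone, so that aldol condensation of the O-bound methylene or aldehyde self-condensation takes over. The fallback sets the C3–aryl bond by an oxidative 1,2-aryl shift instead. It sets out from chromene aldehyde 5 and comes back at target 15. Aldehyde 5 is condensed (KOH, EtOH, rt, Claisen–Schmidt) with 1-[2-hydroxy-4-(methoxymethoxy)phenyl]ethan-1-one F1, made from 2',4'-dihydroxyacetophenone with MOMCl and K2CO3. This gives the 2'-hydroxychalcone (E)-1-[2-hydroxy-4-(methoxymethoxy)phenyl]-3-[7-methoxy-8-(methoxymethoxy)-2,2-dimethyl-2H-chromen-5-yl]prop-2-en-1-one F2. Thallium(III) nitrate in MeOH/HC(OMe)3 rearranges it to the racemic β-keto acetal 1-[2-hydroxy-4-(methoxymethoxy)phenyl]-3,3-dimethoxy-2-[7-methoxy-8-(methoxymethoxy)-2,2-dimethyl-2H-chromen-5-yl]propan-1-one F3. HCl in MeOH then closes the pyranone with loss of methanol and cleaves both MOM ethers, giving 15 directly.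

Step 8: the keto aldehyde may undergo base-induced intramolecular aldol condensation (benzofuran formation) during the alkylation. The fallback carries the aldehyde at the alcohol oxidation level. It sets out from 11 and 9 and comes back at precursor 12. Aldehyde 11 is reduced (NaBH4, MeOH, 0 °C) to 2-(hydroxymethyl)-5-(methoxymethoxy)phenol F4. Its phenol is alkylated with bromoketone 9 (K2CO3, acetone, rt) to 2-[2-(hydroxymethyl)-5-(methoxymethoxy)phenoxy]-1-[7-methoxy-8-(methoxymethoxy)-2,2-dimethyl-2H-chromen-5-yl]ethan-1-one F5. MnO2 in CH2Cl2 then oxidises the benzylic alcohol to 12.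

Step 10: sulfamate formation at the hindered tertiary carbinol may be slow, or ionisation may lead to substitution or α-ketol rearrangement instead of elimination. The fallback removes the hydroxyl reductively and then dehydrogenates. It sets out from 13 and comes back at 14. SmI2 in THF/MeOH at −78 °C deoxygenates the α-ketol to racemic 3-[7-methoxy-8-(methoxymethoxy)-2,2-dimethyl-2H-chromen-5-yl]-7-(methoxymethoxy)chroman-4-one F6. DDQ in dioxane at 80 °C then dehydrogenates this isoflavanone across C2–C3 to 14.

Further compounds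
F1 | step 9 | 1-[2-hydroxy-4-(methoxymethoxy)phenyl]ethan-1-one | CC(=O)c1ccc(OCOC)cc1O
F2 | step 9 | (E)-1-[2-hydroxy-4-(methoxymethoxy)phenyl]-3-[7-methoxy-8-(methoxymethoxy)-2,2-dimethyl-2H-chromen-5-yl]prop-2-en-1-one | COCOc1ccc(C(=O)/C=C/c2cc(OC)c(OCOC)c3OC(C)(C)C=Cc23)c(O)c1
F3 | step 9 | racemic 1-[2-hydroxy-4-(methoxymethoxy)phenyl]-3,3-dimethoxy-2-[7-methoxy-8-(methoxymethoxy)-2,2-dimethyl-2H-chromen-5-yl]propan-1-one | COCOc1ccc(C(=O)C(C(OC)OC)c2cc(OC)c(OCOC)c3OC(C)(C)C=Cc23)c(O)c1
F4 | step 8 | 2-(hydroxymethyl)-5-(methoxymethoxy)phenol | COCOc1ccc(CO)c(O)c1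
F5 | step 8 | 2-[2-(hydroxymethyl)-5-(methoxymethoxy)phenoxy]-1-[7-methoxy-8-(methoxymethoxy)-2,2-dimethyl-2H-chromen-5-yl]ethan-1-one | OCc1ccc(OCOC)cc1OCC(=O)c1cc(OC)c(OCOC)c2OC(C)(C)C=Cc12
F6 | step 10 | racemic 3-[7-methoxy-8-(methoxymethoxy)-2,2-dimethyl-2H-chromen-5-yl]-7-(methoxymethoxy)chroman-4-one | COc1cc(C2COc3cc(OCOC)ccc3C2=O)c2C=CC(C)(C)Oc2c1OCOC
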